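Locants: C1 CH(O-angeloyl), C2 CH2, C3 CH(OH), C4–C5–C6–C7 the cyclobutane (C4 carries CH3, C6 is bonded to C11, C5 and C7 carry the ketone ring), C8 C=O, C9 CH2, C10 CH(CH3), C11 C(CH3)(CH2OAc), C12 the acetoxymethyl carbon.
Retrosynthesis: remove the two acyl groups and tie C12 (as a carboxyl) to the C3 oxygen as a δ-lactone; cut C10–CH3 (cuprate) and C9–C10 (aldol condensation) of the ketone ring; then cut C2–C3 and C6–C11 together, which leaves a 3-formyl cyclobutenyl methyl ketone and a 2-methylacetoacetate unit (C2–C1–C11–C12).
Enabling feature: C3 (on C4) and C6 sit 1,3-cis on the cyclobutane, C3–OH/C1–O is an aldol pair, C11 is the α-carbon of a β-keto acid derivative and C6 is β to the C8 ketone through C7, so a strained C6=C7 cyclobutenyl enone can take up a lactone-tethered enolate.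
Forward: (+)-verbenone is cleaved to cis-pinononic acid (cyclobutane first), one geminal methyl is oxidised by directed 1,5-hydrogen transfer (it becomes C3), the cyclobutenyl aldehyde is made, the key step builds the seven-membered ring as a lactone-bridged bicyclo[4.1.1]octane, the six-membered ketone ring is re-closed on the opposite face, and the esters are set last.
Stereochemistry: C4 from verbenone plus the cis-selective hydrogen transfer; C3 from the chiral titanium catalyst; C11 and C6 from the lactone tether; C5 and C7 by exo equilibration; C10 by cuprate addition anti to the C4 methyl; C1 by hydride attack from the lactone face.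

Key step: step 7

Assumption: Ti(OiPr)4/(R)-BINOL is taken to deliver the dienol ether to the aldehyde face that gives the (R)-carbinol at C3, as with simple aldehydes of the same priority pattern; if the sense or a substrate bias opposes this, (S)-BINOL is used.

Step 1
Reactants: 1 (1R,5R)-(+)-verbenone
Product: 2 (1R,3S)-3-acetyl-2,2-dimethylcyclobutane-1-carboxylic acid (cis-pinononic acid)
Conditions: RuCl3·xH2O (cat.), NaIO4, CCl4/MeCN/H2O, 23 °C
Reagents that add atoms: sodium periodate [Na+].[O-]I(=O)(=O)=O; water O
Why: RuO4 formed in the flask cleaves the enone C=C and degrades the resulting α-keto acid with loss of CO2 (oxidative alkene cleavage), which leaves both bridgehead stereocentres untouched, so acetyl and carboxyl stay cis on the cyclobutane.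

Step 2
Reactants: 2 (1R,3S)-cis-pinononic acid
Product: 4 (1R,3S)-3-acetyl-2,2-dimethylcyclobutane-1-carboxamide, via acyl imidazole 3 (not isolated)
Conditions: CDI, THF, 23 °C; then NH3 (7 M in MeOH), 0 °C
Reagents that add atoms: ammonia N
Why: Acyl imidazole activation and ammonolysis (amide coupling) should give the primary carboxamide that serves as the hydrogen-abstracting group, without epimerising the α-stereocentre.

Step 3
Reactants: 4 (1R,3S)-3-acetyl-2,2-dimethylcyclobutane-1-carboxamide
Product: 6 cis-fused γ-lactone 6-acetyl-5-methyl-3-oxabicyclo[3.2.0]heptan-2-one, via iminolactone hydroiodide 5 (not isolated)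
Conditions: t-BuOCl, I2, PhH, hν, 25 °C; then H2O/THF, 40 °C
Reagents that add atoms: water O
Why: The N-iodoamide should give an amidyl radical that abstracts hydrogen through a six-membered transition state only from the geminal methyl cis to the carboxamide (Hofmann–Löffler–Freytag-type 1,5-hydrogen transfer); iodide displacement by the amide oxygen and hydrolysis then give the lactone and make C4 a stereocentre of defined configuration.

Step 4
Reactants: 6 cis-fused γ-lactone
Product: 7 S-ethyl 3-acetyl-2-(hydroxymethyl)-2-methylcyclobutane-1-carbothioate (all three groups cis)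
Conditions: AlMe3, EtSH, CH2Cl2, 0 to 23 °C
Reagents that add atoms: ethanethiol CCS
Why: The aluminium thiolate should open the lactone by acyl substitution (lactone thiolysis), freeing the hydroxymethyl group (C3) and leaving the carboxyl carbon (C10) as a thioester that can later be reduced selectively; 7 is taken on at once because it can relactonise.

Step 5
Reactants: 7 S-ethyl 3-acetyl-2-(hydroxymethyl)-2-methylcyclobutane-1-carbothioate
Product: 8 S-ethyl 3-acetyl-4-formyl-4-methylcyclobut-2-ene-1-carbothioate (formyl cis to the thioester)
Conditions: IBX, 4-methoxypyridine N-oxide, DMSO, 25 °C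
Reagents that add atoms: none
Why: IBX should oxidise the primary alcohol and then dehydrogenate the ketone through its enol (IBX dehydrogenation), which can only end in the C6=C7 enone because the methyl side has no β-hydrogen; the N-oxide complex allows 25 °C, needed because a 3-formylcyclobutene opens electrocyclically on heating, and 8 is used directly.

Step 6
Reactants: 9 tert-butyl 2-methyl-3-oxobutanoate
Product: 11 1-tert-butoxy-2-methyl-1,3-bis(trimethylsilyloxy)buta-1,3-diene, via silyl enol ether 10 (not isolated)
Conditions: TMSCl, Et3N, PhH, 23 °C; then LDA, THF, −78 °C, TMSCl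
Reagents that add atoms: chlorotrimethylsilane C[Si](C)(C)Cl
Why: O-silylation of the β-keto ester followed by γ-deprotonation and a second O-silylation (silyl dienol ether formation) should give a γ-nucleophilic diene for a vinylogous Mukaiyama aldol reaction.

Step 7
Reactants: 8 S-ethyl 3-acetyl-4-formyl-4-methylcyclobut-2-ene-1-carbothioate; 11 1-tert-butoxy-2-methyl-1,3-bis(trimethylsilyloxy)buta-1,3-diene
Product: 14 lactone-bridged tricyclic keto thioester, via silylated aldol adduct 12 (not isolated), via keto lactone 13 (not isolated)
Conditions: Ti(OiPr)4/(R)-BINOL (20 mol %), 4 Å MS, THF, −78 to −20 °C; then TFA, CH2Cl2, 0 to 23 °C; then DBU, CH2Cl2, 23 °C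
Reagents that add atoms: none
Why: Proposed new method: a reagent-controlled vinylogous Mukaiyama aldol addition of 11 to the aldehyde of 8 forms C2–C3, acid then removes the silyl and tert-butyl groups and closes the β-keto δ-lactone 13 (6-exo-trig acylation by the C3 hydroxyl), and DBU deprotonates this cyclic 1,3-dicarbonyl, whose α-carbon C11 adds to C6 of the cyclobutenyl ketone to form C6–C11 (7-exo-trig with respect to C6=C7), closing the seven-membered carbocycle and the bicyclo[4.1.1]octane. The closest known reaction types are the conjugate addition of 2-alkyl-1,3-diones to enones and formal (4+3) annulations of 1,3-bis(silyl enol ethers) with 1,4-dielectrophiles; what is new is the intramolecular, bridging addition to a cyclobutene, where release of the extra strain of the ring C=C should make the addition downhill and irreversible. C3 is set by the titanium–BINOL catalyst; C11 is fixed by the lactone, because C3 and C11 become bridgeheads of a bicyclo[3.2.2] system and only one relative configuration can close; C6 is set by delivery of C11 on the face that carries C3; C5 and C7 end exo by base equilibration (C5 through the vinylogous enolate before addition, C7 through the ketone enolate after it). The step needs aldehyde over enone and thioester chemoselectivity in the aldol stage, expected from the higher reactivity of the aldehyde towards the Lewis acid catalyst, and C- over O-alkylation in the conjugate addition, expected for a soft, fully substituted 1,3-dicarbonyl carbon. The 1,3-cis disposition of C3 and C6 on the cyclobutene, inherited from verbenone, holds the nucleophile over the acceptor.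

Step 8
Reactants: 14 lactone-bridged tricyclic keto thioester
Product: 16 tetracyclic enone lactone, via keto aldehyde 15 (not isolated)
Conditions: Et3SiH, 10% Pd/C, acetone, 23 °C; then Bn2NH·CF3CO2H, PhH, 50 °C
Reagents that add atoms: none
Why: Hydrosilane reduction of the thioester on palladium (Fukuyama reduction) should give the aldehyde beside ketones and lactone, and the ammonium salt then effects an intramolecular aldol condensation of the acetyl methyl (C9) with the aldehyde (C10), possible only when both groups are exo, which closes the bicyclo[3.1.1]heptenone.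

Step 9
Reactants: 16 tetracyclic enone lactone
Product: 17 C1 alcohol (hydroxyl trans to the lactone bridge)
Conditions: NaBH4, MeOH/CH2Cl2 (1:1), −78 °C
Reagents that add atoms: none
Why: At low temperature borohydride should reduce the saturated, acyl-activated C1 ketone before the conjugated enone (chemoselective ketone reduction), with hydride arriving past the flat lactone bridge and not past the C11 methyl and C5–H, which puts the C1 hydroxyl on the side required.

Step 10
Reactants: 17 C1 alcohol
Product: 18 C1 angelate
Conditions: angelic acid, 2,4,6-trichlorobenzoyl chloride, Et3N, PhMe, 23 °C; then 17, 80 °C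
Reagents that add atoms: angelic acid C/C=C(/C)C(=O)O
Why: The mixed anhydride should acylate the hindered secondary alcohol without Z to E isomerisation (Yamaguchi esterification), the C3 oxygen being protected inside the lactone.

Step 11
Reactants: 18 C1 angelate
Product: 19 C10-methyl triethylsilyl enol ether
Conditions: Me2CuLi, TESCl, THF, −78 °C; then Et3N
Reagents that add atoms: lithium dimethylcuprate [Li+].C[Cu-]C; chlorotriethylsilane CC[Si](Cl)(CC)CC
Why: Conjugate addition of the cuprate to the enone (1,4-addition) should occur on the face next to C6–H and away from the C4 methyl, which sets C10, and trapping the enolate as its silyl enol ether masks the C8 ketone for the next step; the hindered angelate is a much poorer acceptor.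

Step 12
Reactants: 19 C10-methyl triethylsilyl enol ether
Product: 20 diol (C3 hydroxyl and C12 primary alcohol free)
Conditions: LiBH4, THF, −20 to 0 °C
Reagents that add atoms: none
Why: LiBH4 should reduce the bridged δ-lactone faster than the conjugated, α-branched angelate (chemoselective lactone reduction), releasing the C3 hydroxyl and the primary alcohol at once.

Step 13
Reactants: 20 diol
Product: 22 target CNP0212099.1, via acetate silyl enol ether 21 (not isolated)
Conditions: AcCl, 2,4,6-collidine, CH2Cl2, −78 °C; then AcOH/THF/H2O, 23 °C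
Reagents that add atoms: acetyl chloride CC(=O)Cl
Why: Acetyl chloride with collidine at low temperature should acylate the primary alcohol in preference to the hindered secondary C3 hydroxyl (selective acylation), and mild acid then hydrolyses the silyl enol ether to the C8 ketone.

Compound list
1 | (1R,5R)-(+)-verbenone, 4,6,6-trimethylbicyclo[3.1.1]hept-3-en-2-one | CC1=CC(=O)[C@@H]2C[C@H]1C2(C)C | starting material
2 | (1R,3S)-3-acetyl-2,2-dimethylcyclobutane-1-carboxylic acid (cis-pinononic acid; acetyl and carboxyl cis) | CC(=O)[C@H]1C[C@@H](C(=O)O)C1(C)C | intermediate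
3 | N-acyl imidazole of 2 | CC(=O)[C@H]1C[C@@H](C(=O)n2ccnc2)C1(C)C | intermediate
4 | (1R,3S)-3-acetyl-2,2-dimethylcyclobutane-1-carboxamide | CC(=O)[C@H]1C[C@@H](C(N)=O)C1(C)C | intermediate
5 | iminolactone hydroiodide (6-acetyl-2-iminio-5-methyl-3-oxabicyclo[3.2.0]heptane iodide, cis ring fusion) | CC(=O)[C@H]1C[C@H]2C(=[NH2+])OC[C@@]12C.[I-] | intermediate
6 | 6-acetyl-5-methyl-3-oxabicyclo[3.2.0]heptan-2-one (cis-fused γ-lactone, acetyl cis to the lactone ring) | CC(=O)[C@H]1C[C@H]2C(=O)OC[C@@]12C | intermediate
7 | S-ethyl 3-acetyl-2-(hydroxymethyl)-2-methylcyclobutane-1-carbothioate (thioester, hydroxymethyl and acetyl all cis) | CCSC(=O)[C@@H]1C[C@H](C(C)=O)[C@]1(C)CO | intermediate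
8 | S-ethyl 3-acetyl-4-formyl-4-methylcyclobut-2-ene-1-carbothioate (formyl cis to the thioester) | CCSC(=O)[C@@H]1C=C(C(C)=O)[C@]1(C)C=O | intermediate
9 | tert-butyl 2-methyl-3-oxobutanoate | CC(=O)C(C)C(=O)OC(C)(C)C | starting material
10 | tert-butyl 2-methyl-3-(trimethylsilyloxy)but-2-enoate (E/Z mixture) | CC(O[Si](C)(C)C)=C(C)C(=O)OC(C)(C)C | intermediate
11 | 1-tert-butoxy-2-methyl-1,3-bis(trimethylsilyloxy)buta-1,3-diene (E/Z mixture) | C=C(O[Si](C)(C)C)C(C)=C(OC(C)(C)C)O[Si](C)(C)C | intermediate
12 | silylated aldol adduct: 8 with its formyl carbon turned into the (R)-CH(OSiMe3)CH2C(=O)C(CH3)=C(OtBu)OSiMe3 chain | CCSC(=O)[C@@H]1C=C(C(C)=O)[C@]1(C)[C@H](O[Si](C)(C)C)CC(=O)C(C)=C(OC(C)(C)C)O[Si](C)(C)C | intermediate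
13 | keto lactone: 3-methyloxane-2,4-dione bonded at its C6 (R) to C4 of the cyclobutene; the methyl-bearing carbon is stereolabile (enolised) | CCSC(=O)[C@@H]1C=C(C(C)=O)[C@]1(C)[C@H]1CC(=O)C(C)C(=O)O1 | intermediate
14 | lactone-bridged tricyclic keto thioester: cyclobutane C4–C7 bridged by C3–C2–C1–C11 (bicyclo[4.1.1]octane), δ-lactone C3–O–C12(=O)–C11, C1 ketone, exo acetyl on C7, exo C(=O)SEt on C5 | CCSC(=O)[C@H]1[C@H]2[C@@H](C(C)=O)[C@]1(C)[C@H]3CC(=O)[C@]2(C)C(=O)O3 | intermediate
15 | keto aldehyde: 14 with CHO in place of C(=O)SEt | O=C[C@H]1[C@H]2[C@@H](C(C)=O)[C@]1(C)[C@H]3CC(=O)[C@]2(C)C(=O)O3 | intermediate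
16 | tetracyclic enone lactone: bicyclo[3.1.1]hept-3-en-2-one ring (C8 ketone, C9=C10) closed on the exo face; C1 ketone and lactone kept | O=C1C=C[C@H]2[C@H]3[C@@H]1[C@]2(C)[C@H]4CC(=O)[C@]3(C)C(=O)O4 | intermediate
17 | C1 alcohol: 16 with C1–OH trans to the lactone bridge | O=C1C=C[C@H]2[C@H]3[C@@H]1[C@]2(C)[C@H]4C[C@@H](O)[C@]3(C)C(=O)O4 | intermediate
18 | C1 angelate: the (Z)-2-methylbut-2-enoate of 17 | O=C1C=C[C@H]2[C@H]3[C@@H]1[C@]2(C)[C@H]4C[C@@H](OC(=O)/C(C)=C\C)[C@]3(C)C(=O)O4 | intermediate
19 | C10-methyl triethylsilyl enol ether: C10 methyl on the face of C6–H, C8 as C(OSiEt3)=C9 | CC[Si](CC)(CC)OC1=C[C@@H](C)[C@H]2[C@H]3[C@@H]1[C@]2(C)[C@H]4C[C@@H](OC(=O)/C(C)=C\C)[C@]3(C)C(=O)O4 | intermediate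
20 | diol: lactone of 19 reduced to C3–OH and C12H2–OH | CC[Si](CC)(CC)OC1=C[C@@H](C)[C@H]2[C@H]3[C@@H]1[C@]2(C)[C@H](O)C[C@@H](OC(=O)/C(C)=C\C)[C@]3(C)CO | intermediate
21 | acetate silyl enol ether: primary acetate of 20 | CC[Si](CC)(CC)OC1=C[C@@H](C)[C@H]2[C@H]3[C@@H]1[C@]2(C)[C@H](O)C[C@@H](OC(=O)/C(C)=C\C)[C@]3(C)COC(C)=O | intermediate
22 | target CNP0212099.1 (longipinan-type keto diester: C1 angelate, C3 hydroxyl, C12 acetate, C8 ketone) | O=C1C[C@@H](C)[C@H]2[C@H]3[C@@H]1[C@]2(C)[C@H](O)C[C@@H](OC(=O)/C(C)=C\C)[C@]3(C)COC(C)=O | target

Total step count: 13. Longest linear sequence: 12 steps (steps 1 to 5 and 7 to 13).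

Steps most likely to fail

Step 7. What may go wrong: erosion of facial selectivity in the aldol stage when the catalyst works against the bias of the α-quaternary aldehyde, electrocyclic opening of the formylcyclobutene before it reacts, or failure of the hindered bridging conjugate addition. The fallback uses known chemistry and reverses the order of bond formation. It sets out from 8 and comes back at 14. Conjugate addition of β-keto ester 9 to the enone of 8 under a cinchona-derived amine–squaramide catalyst, a known way to make quaternary centres from α-substituted β-keto esters and enones, should give the Michael adduct F1 with C11 set by the catalyst. Base-mediated intramolecular aldol addition of the methyl ketone to the aldehyde (DBU or pyrrolidine/AcOH) should give the aldol product F2 under reversible conditions. TFA then cleaves the tert-butyl ester and closes the lactone, which only the C3 epimer with oxygen on the carboxyl side can form, to give 14.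

Step 5. What may go wrong: thermal electrocyclic ring opening of the 3-formylcyclobutene while it accumulates during a slow dehydrogenation, or stalling at the keto aldehyde. The fallback sets out from 7 and comes back at 8, and introduces the double bond last by an elimination that runs at 0 °C. Dess–Martin oxidation at 0 °C should give the keto aldehyde F3. PhSeCl in EtOAc should selenenylate the ketone through its more substituted enol to give the α-selanyl ketone F4. H2O2 with pyridine at 0 °C then gives 8 by selenoxide syn-elimination towards C6, the only carbon with a β-hydrogen, and 8 is taken into step 7 at once.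

Step 12. What may go wrong: hydride attack on the angelate, or transfer of the angeloyl group to the alkoxides that form at C3 and at the primary carbon. The fallback sets out from 17 and comes back at 22, and reduces the lactone before any angelate is present. Cuprate addition to 17 with excess TESCl should give the bis(triethylsilyl) compound F5 (C1 silyl ether, C8 silyl enol ether, C10 methyl). LiBH4 should give the diol F6. AcCl with collidine should give the primary acetate F7, and TBSOTf with 2,6-lutidine the C3 silyl ether F8. PPTS in MeOH should remove both triethylsilyl groups to give the hydroxy ketone F9. Yamaguchi angeloylation should give the angelate F10, and HF·pyridine then gives 22.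

Further compounds
F1 | step 7 | Michael adduct: 8 with C6 bonded to the quaternary carbon C(CH3)(COCH3)(CO2tBu), acetyl and thioester exo | CCSC(=O)[C@H]1[C@H]([C@](C)(C(C)=O)C(=O)OC(C)(C)C)[C@@H](C(C)=O)[C@]1(C)C=O
F2 | step 7 | aldol product: seven-membered β-hydroxy ketone with the tert-butyl ester on C11 | CCSC(=O)[C@H]1[C@H]2[C@@H](C(C)=O)[C@]1(C)[C@H](O)CC(=O)[C@]2(C)C(=O)OC(C)(C)C
F3 | step 5 | S-ethyl 3-acetyl-2-formyl-2-methylcyclobutane-1-carbothioate (all cis) | CCSC(=O)[C@@H]1C[C@H](C(C)=O)[C@]1(C)C=O
F4 | step 5 | S-ethyl 3-acetyl-2-formyl-2-methyl-3-(phenylselanyl)cyclobutane-1-carbothioate (mixture at the selenium-bearing carbon) | CCSC(=O)[C@@H]1CC([Se]c2ccccc2)(C(C)=O)[C@]1(C)C=O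
F5 | step 12 | bis(triethylsilyl) compound: C1 silyl ether, C8 silyl enol ether, C10 methyl, lactone intact | CC[Si](CC)(CC)OC1=C[C@@H](C)[C@H]2[C@H]3[C@@H]1[C@]2(C)[C@H]4C[C@@H](O[Si](CC)(CC)CC)[C@]3(C)C(=O)O4
F6 | step 12 | diol from F5: C3–OH and primary alcohol free | CC[Si](CC)(CC)OC1=C[C@@H](C)[C@H]2[C@H]3[C@@H]1[C@]2(C)[C@H](O)C[C@@H](O[Si](CC)(CC)CC)[C@]3(C)CO
F7 | step 12 | primary acetate of F6 | CC[Si](CC)(CC)OC1=C[C@@H](C)[C@H]2[C@H]3[C@@H]1[C@]2(C)[C@H](O)C[C@@H](O[Si](CC)(CC)CC)[C@]3(C)COC(C)=O
F8 | step 12 | C3 tert-butyldimethylsilyl ether of F7 | CC[Si](CC)(CC)OC1=C[C@@H](C)[C@H]2[C@H]3[C@@H]1[C@]2(C)[C@H](O[Si](C)(C)C(C)(C)C)C[C@@H](O[Si](CC)(CC)CC)[C@]3(C)COC(C)=O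
F9 | step 12 | hydroxy ketone: C1–OH and C8 ketone free, C3 silyl ether, primary acetate | O=C1C[C@@H](C)[C@H]2[C@H]3[C@@H]1[C@]2(C)[C@H](O[Si](C)(C)C(C)(C)C)C[C@@H](O)[C@]3(C)COC(C)=O
F10 | step 12 | C1 angelate of F9 | O=C1C[C@@H](C)[C@H]2[C@H]3[C@@H]1[C@]2(C)[C@H](O[Si](C)(C)C(C)(C)C)C[C@@H](OC(=O)/C(C)=C\C)[C@]3(C)COC(C)=O
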